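**Plan**

1. Locants: ring C1 (stereocentre), C2, C3=C4(CH3), C5, C6; C7 is the alkene carbon on C1, C8–C9 the ethylene link, C10=C11 the Z chain alkene. Cuts: C7=CH2 (ketone methylenation); ring bond C4–C5, traded for a C7–C5 bond of a cyclobutanol; C7–C8 (Grignard plus cyclobutanone); C1–C2 (hydrazone alkylation); chain at C12–C13, C9–C10 and the C11 methyl.
2. Enabling feature: C7 sits on C1 and is 1,4 to ring CH2 C5 through C1–C6, so C7–C1–C6–C5 can be folded into a tert-cyclobutanol. With a (Z)-3-iodobut-2-enyl arm (C2–C3=C4) on C1, palladium held at C4 cleaves the strained C7–C5 bond and joins C4 to C5: the four-membered ring opens as the cyclohexene closes and C7 becomes the ketone.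
3. Forward: all-S C20 alcohol → iodide → one-pot propargylation/hydroxyethylation → Z-selective methylmagnesiation → bromide (chain C8–C28); cyclobutanone → RAMP hydrazone → alkylation → ketone; Grignard union at C7–C8; ring-opening/ring-closing coupling; methylenation.
4. Stereochemistry: chain centres (S,S,S) from catalyst-controlled iridium hydrogenation of (E,E,E)-geranylgeraniol; Z alkene from syn-carbomagnesiation; ring centre (R) from the RAMP auxiliary, carried through unchanged; position and geometry of the ring alkene from the (Z)-alkenyl iodide.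

Key step: step 12

Remark: the chain alkene of the target is read as Z and the three chain methyl centres as S (mirror image of the natural phytyl series); for 22 the expected major epimer is drawn and both epimers should lead to the same ketone; the C=N geometry of 19 is left undefined.

**Step 1**
Reactants: 1 (2E,6E,10E)-geranylgeraniol
Product: 2 (3S,7S,11S)-3,7,11,15-tetramethylhexadecan-1-ol
Conditions: H2 (50 bar), [Ir(cod)(L*)][B(C6H3(CF3)2)4] (1 mol%; L* = enantiopure bicyclic pyridyl di-tert-butylphosphinite P,N ligand, the enantiomer opposite to the one that gives the natural 3R,7R,11R series), CH2Cl2, rt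
Reagents that add atoms: none
Why: Iridium P,N-catalysed asymmetric hydrogenation of (E)-trisubstituted alkenes is catalyst-controlled at each double bond, so the three E alkenes of identical substitution pattern should be reduced from the same face to set C3, C7 and C11 as S, while the terminal isopropylidene is reduced without creating a centre.

**Step 2**
Reactants: 2 (3S,7S,11S)-3,7,11,15-tetramethylhexadecan-1-ol
Product: 3 (3S,7S,11S)-1-iodo-3,7,11,15-tetramethylhexadecane
Conditions: I2, PPh3, imidazole, CH2Cl2, 0 °C → rt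
Reagents that add atoms: iodine, II
Why: Appel-type iodination of a primary alcohol is an SN2 displacement at C1 and leaves the remote stereocentres untouched.

**Step 3**
Reactants: 3 (3S,7S,11S)-1-iodo-3,7,11,15-tetramethylhexadecane; 4 propyne
Product: 7 (8S,12S,16S)-8,12,16,20-tetramethylhenicos-3-yn-1-ol, via 1,3-dilithiopropyne 5 (not isolated), via lithium alkynide 6 (not isolated)
Conditions: 4, n-BuLi (2 equiv), TMEDA, Et2O/hexane, −78 → 0 °C; then 3, THF, −78 °C → rt; then oxirane (excess), DMPU, −20 °C → rt; H2O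
Reagents that add atoms: oxirane, C1CO1
Why: One-pot sequential alkylation of 1,3-dilithiopropyne, in which the sp3 carbanion terminus, the more nucleophilic site, displaces the primary iodide (SN2) and the lithium alkynide left behind is trapped in the same flask by DMPU-promoted opening of oxirane, should give the homopropargylic alcohol that directs the next step.

**Step 4**
Reactants: 7 (8S,12S,16S)-8,12,16,20-tetramethylhenicos-3-yn-1-ol
Product: 9 (3Z,8S,12S,16S)-4,8,12,16,20-pentamethylhenicos-3-en-1-ol, via alkenylmagnesium alkoxide 8 (not isolated)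
Conditions: Fe(acac)3 (20 mol%), MeMgBr (5 equiv), THF, −78 → 0 °C; then aq NH4Cl
Reagents that add atoms: methylmagnesium bromide, C[Mg]Br
Why: Iron-catalysed, alkoxide-directed syn-carbomagnesiation of a homopropargylic alcohol delivers methyl to the distal alkyne carbon and magnesium to the proximal one in a five-membered chelate, so protonation should give the trisubstituted alkene with methyl trans to the hydroxyethyl arm, i.e. the Z isomer.

**Step 5**
Reactants: 9 (3Z,8S,12S,16S)-4,8,12,16,20-pentamethylhenicos-3-en-1-ol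
Product: 10 (3Z,8S,12S,16S)-1-bromo-4,8,12,16,20-pentamethylhenicos-3-ene
Conditions: CBr4, PPh3, CH2Cl2, 0 °C
Reagents that add atoms: carbon tetrabromide, BrC(Br)(Br)Br
Why: Appel bromination of the primary homoallylic alcohol is neutral and should not touch the Z alkene or the stereocentres.

**Step 6**
Reactants: 11 but-2-yn-1-ol
Product: 13 (Z)-3-iodobut-2-en-1-ol, via sodium alkenylalanate 12 (not isolated)
Conditions: NaAlH2(OCH2CH2OMe)2 (Red-Al), THF, 0 °C → rt; then I2, THF, −78 → 0 °C
Reagents that add atoms: iodine, II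
Why: Hydroxyl-directed trans-hydroalumination of the propargylic alcohol places aluminium on C3 in a five-membered alanate, and iodinolysis with retention gives the alkenyl iodide with iodine cis to the CH2OH group.

**Step 7**
Reactants: 13 (Z)-3-iodobut-2-en-1-ol
Product: 14 (Z)-1-bromo-3-iodobut-2-ene
Conditions: CBr4, PPh3, CH2Cl2, 0 °C, dark
Reagents that add atoms: carbon tetrabromide, BrC(Br)(Br)Br
Why: Appel bromination of the primary allylic alcohol gives the allylic bromide without scrambling the alkenyl iodide geometry.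

**Step 8**
Reactants: 15 cyclobutanone; 16 (R)-1-amino-2-(methoxymethyl)pyrrolidine (RAMP)
Product: 17 (R)-N-cyclobutylidene-2-(methoxymethyl)pyrrolidin-1-amine
Conditions: neat, 4 Å MS, rt → 50 °C
Reagents that add atoms: none
Why: Hydrazone condensation of the unhindered strained ketone with the chiral hydrazine is fast and installs the auxiliary.

**Step 9**
Reactants: 17 (R)-N-cyclobutylidene-2-(methoxymethyl)pyrrolidin-1-amine; 14 (Z)-1-bromo-3-iodobut-2-ene
Product: 19 (R)-N-[(2R)-2-[(Z)-3-iodobut-2-en-1-yl]cyclobutylidene]-2-(methoxymethyl)pyrrolidin-1-amine, via lithium azaenolate 18 (not isolated)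
Conditions: LiN(iPr)2 (LDA), THF, 0 °C; then 14, −100 → −78 °C
Reagents that add atoms: none
Why: Enders RAMP-hydrazone alkylation: the methoxy-chelated lithium azaenolate is alkylated by the reactive allylic bromide on the face dictated by the auxiliary, which for RAMP (mirror image of the SAMP outcome) should set the new α-centre as R, and the alkenyl iodide is inert to the azaenolate at low temperature.

**Step 10**
Reactants: 19 (R)-N-[(2R)-2-[(Z)-3-iodobut-2-en-1-yl]cyclobutylidene]-2-(methoxymethyl)pyrrolidin-1-amine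
Product: 20 (R)-2-[(Z)-3-iodobut-2-en-1-yl]cyclobutan-1-one
Conditions: sat. aq oxalic acid, Et2O, rt (two-phase)
Reagents that add atoms: water, O
Why: Mild two-phase oxalic acid hydrolysis cleaves the hydrazone without enolising the α-stereocentre of the strained ketone, and the auxiliary can be recovered.

**Step 11**
Reactants: 10 (3Z,8S,12S,16S)-1-bromo-4,8,12,16,20-pentamethylhenicos-3-ene; 20 (R)-2-[(Z)-3-iodobut-2-en-1-yl]cyclobutan-1-one
Product: 22 (1S,2R)-2-[(Z)-3-iodobut-2-en-1-yl]-1-[(3Z,8S,12S,16S)-4,8,12,16,20-pentamethylhenicos-3-en-1-yl]cyclobutan-1-ol, via Grignard reagent 21 (not isolated)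
Conditions: 10, Mg, THF, rt; then 20, LaCl3·2LiCl, THF, −78 → −20 °C; aq NH4Cl
Reagents that add atoms: none
Why: Grignard 1,2-addition to the strained, highly electrophilic cyclobutanone (the lanthanum salt suppresses enolisation) joins the two fragments; the alkyl group should enter trans to the 2-substituent, but the carbinol configuration is of no consequence because this carbon becomes the ketone in step 12, and an alkylmagnesium halide does not exchange with the alkenyl iodide at −78 °C.

**Step 12**
Reactants: 22 (1S,2R)-2-[(Z)-3-iodobut-2-en-1-yl]-1-[(3Z,8S,12S,16S)-4,8,12,16,20-pentamethylhenicos-3-en-1-yl]cyclobutan-1-ol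
Product: 25 (4Z,9S,13S,17S)-5,9,13,17,21-pentamethyl-1-[(1R)-4-methylcyclohex-3-en-1-yl]docos-4-en-1-one, via alkenylpalladium alkoxide chelate 23 (not isolated), via seven-membered palladacycle 24 (not isolated)
Conditions: Pd(OAc)2 (10 mol%), rac-BINAP (20 mol%), Cs2CO3 (2 equiv), PhMe (0.01 M), 80 °C
Reagents that add atoms: none
Why: Proposed new method: zerovalent palladium inserts into the (Z)-alkenyl iodide, the tertiary cyclobutanolate (no β-hydrogen) displaces iodide to give chelate 23, strain-driven β-carbon elimination cleaves the bond from the carbinol carbon to the unsubstituted ring CH2 to give ketone-bearing palladacycle 24, and C(sp2)–C(sp3) reductive elimination joins that CH2 to the methyl-bearing alkene carbon. The closest known reaction type is the intermolecular palladium-catalysed ring-opening arylation and alkenylation of tert-cyclobutanols with aryl or alkenyl halides, which gives γ-substituted ketones by the same β-carbon elimination; here the halide is tethered so that the coupling closes a ring. The cyclohexene closes by reductive elimination from the seven-membered palladacycle 24 (formally a 6-exo attack of the released primary alkyl on the alkenyl carbon), and the cis arrangement the ring demands across the alkene is fixed by the Z geometry of the iodide, which is retained through oxidative addition and reductive elimination. No new stereocentre is created: the ring centre is the untouched substituted carbon of the cyclobutane and the carbinol centre becomes the carbonyl carbon, so the epimers of 22 should converge. The step needs cleavage on the CH2 side and not on the CH side, and reductive elimination faster than β-hydride elimination; the first is expected because β-carbon elimination at palladium favours the primary alkyl–metal bond and the alternative would give a palladacyclopentene whose only coupling exit is a strained cyclobutene, the second is helped by the wide-bite-angle bisphosphine and the ease of six-membered ring formation.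

**Step 13**
Reactants: 25 (4Z,9S,13S,17S)-5,9,13,17,21-pentamethyl-1-[(1R)-4-methylcyclohex-3-en-1-yl]docos-4-en-1-one
Product: 26 (4R)-1-methyl-4-[(5Z,10S,14S,18S)-6,10,14,18,22-pentamethyltricosa-1,5-dien-2-yl]cyclohex-1-ene
Conditions: Cp2Ti(μ-Cl)(μ-CH2)AlMe2 (Tebbe reagent), pyridine, THF/PhMe, −40 °C → rt; aq NaOH
Reagents that add atoms: Tebbe reagent (written as the Cp2Ti=CH2·ClAlMe2 adduct), C=[Ti](C1C=CC=C1)C1C=CC=C1.C[Al](C)Cl
Why: Tebbe carbonyl methylenation is non-basic, so the ketone should be converted into the 1,1-disubstituted alkene without epimerising the adjacent ring stereocentre, and the trisubstituted alkenes are inert to the reagent.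

**Compound list**

1 | (2E,6E,10E)-3,7,11,15-tetramethylhexadeca-2,6,10,14-tetraen-1-ol (geranylgeraniol) | CC(C)=CCC/C(C)=C/CC/C(C)=C/CC/C(C)=C/CO | starting material
2 | (3S,7S,11S)-3,7,11,15-tetramethylhexadecan-1-ol | OCC[C@@H](C)CCC[C@@H](C)CCC[C@@H](C)CCCC(C)C | intermediate
3 | (3S,7S,11S)-1-iodo-3,7,11,15-tetramethylhexadecane | ICC[C@@H](C)CCC[C@@H](C)CCC[C@@H](C)CCCC(C)C | intermediate
4 | propyne | CC#C | starting material
5 | 1,3-dilithiopropyne | [Li]CC#C[Li] | intermediate
6 | lithium (6S,10S,14S)-6,10,14,18-tetramethylnonadec-1-yn-1-ide | [Li]C#CCCC[C@@H](C)CCC[C@@H](C)CCC[C@@H](C)CCCC(C)C | intermediate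
7 | (8S,12S,16S)-8,12,16,20-tetramethylhenicos-3-yn-1-ol | OCCC#CCCC[C@@H](C)CCC[C@@H](C)CCC[C@@H](C)CCCC(C)C | intermediate
8 | cyclic (Z)-alkenylmagnesium alkoxide (1-oxa-2-magnesacyclopentane with exocyclic alkylidene, Mg cis to the new methyl) | C/C(CCC[C@@H](C)CCC[C@@H](C)CCC[C@@H](C)CCCC(C)C)=C1/CCO[Mg]1 | intermediate
9 | (3Z,8S,12S,16S)-4,8,12,16,20-pentamethylhenicos-3-en-1-ol | OCC/C=C(/C)CCC[C@@H](C)CCC[C@@H](C)CCC[C@@H](C)CCCC(C)C | intermediate
10 | (3Z,8S,12S,16S)-1-bromo-4,8,12,16,20-pentamethylhenicos-3-ene | BrCC/C=C(/C)CCC[C@@H](C)CCC[C@@H](C)CCC[C@@H](C)CCCC(C)C | intermediate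
11 | but-2-yn-1-ol | CC#CCO | starting material
12 | sodium 2,2-bis(2-methoxyethoxy)-3-methyl-1-oxa-2-aluminatacyclopent-3-ene (cyclic alkenylalanate) | [Na+].CC1=CCO[Al-]1(OCCOC)OCCOC | intermediate
13 | (Z)-3-iodobut-2-en-1-ol | C/C(I)=C/CO | intermediate
14 | (Z)-1-bromo-3-iodobut-2-ene | C/C(I)=C/CBr | intermediate
15 | cyclobutanone | O=C1CCC1 | starting material
16 | (R)-1-amino-2-(methoxymethyl)pyrrolidine (RAMP) | COC[C@H]1CCCN1N | starting material
17 | (R)-N-cyclobutylidene-2-(methoxymethyl)pyrrolidin-1-amine | COC[C@H]1CCCN1N=C1CCC1 | intermediate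
18 | lithium azaenolate of 17 (N-lithio-N-(cyclobut-1-en-1-yl) hydrazide) | COC[C@H]1CCCN1N([Li])C1=CCC1 | intermediate
19 | (R)-N-[(2R)-2-[(Z)-3-iodobut-2-en-1-yl]cyclobutylidene]-2-(methoxymethyl)pyrrolidin-1-amine | COC[C@H]1CCCN1N=C1CC[C@@H]1C/C=C(/C)I | intermediate
20 | (R)-2-[(Z)-3-iodobut-2-en-1-yl]cyclobutan-1-one | O=C1CC[C@@H]1C/C=C(/C)I | intermediate
21 | [(3Z,8S,12S,16S)-4,8,12,16,20-pentamethylhenicos-3-en-1-yl]magnesium bromide | Br[Mg]CC/C=C(/C)CCC[C@@H](C)CCC[C@@H](C)CCC[C@@H](C)CCCC(C)C | intermediate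
22 | (1S,2R)-2-[(Z)-3-iodobut-2-en-1-yl]-1-[(3Z,8S,12S,16S)-4,8,12,16,20-pentamethylhenicos-3-en-1-yl]cyclobutan-1-ol (hydroxyl cis to the iodobutenyl arm) | O[C@]1(CC/C=C(/C)CCC[C@@H](C)CCC[C@@H](C)CCC[C@@H](C)CCCC(C)C)CC[C@@H]1C/C=C(/C)I | intermediate
23 | alkenylpalladium alkoxide chelate from 22 (seven-membered Pd–O chelate; phosphine on palladium not drawn) | O2[C@]1(CC/C=C(/C)CCC[C@@H](C)CCC[C@@H](C)CCC[C@@H](C)CCCC(C)C)CC[C@@H]1C/C=C(/C)[Pd]2 | intermediate
24 | seven-membered alkyl(alkenyl)palladacycle carrying the side-chain ketone (phosphine on palladium not drawn) | O=C(CC/C=C(/C)CCC[C@@H](C)CCC[C@@H](C)CCC[C@@H](C)CCCC(C)C)[C@H]1C/C=C(/C)[Pd]CC1 | intermediate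
25 | (4Z,9S,13S,17S)-5,9,13,17,21-pentamethyl-1-[(1R)-4-methylcyclohex-3-en-1-yl]docos-4-en-1-one | O=C(CC/C=C(/C)CCC[C@@H](C)CCC[C@@H](C)CCC[C@@H](C)CCCC(C)C)[C@H]1CC=C(C)CC1 | intermediate
26 | (4R)-1-methyl-4-[(5Z,10S,14S,18S)-6,10,14,18,22-pentamethyltricosa-1,5-dien-2-yl]cyclohex-1-ene | C=C(CC/C=C(/C)CCC[C@@H](C)CCC[C@@H](C)CCC[C@@H](C)CCCC(C)C)[C@H]1CC=C(C)CC1 | target

**Step count and risks**

Total steps: 13. Longest linear sequence: 8 (steps 1–5, then 11–13).

Steps most likely to fail:

Step 12 (β-carbon elimination toward the substituted ring carbon, or β-hydride elimination from the alkylpalladium before reductive elimination, would give ring-opened or reduced material instead of ring closure). The fallback uses known chemistry and closes the same ring bond. It sets out from bromide 14 and comes back to the route at ketone 25. (S)-4-Benzyloxazolidin-2-one is acylated with but-3-enoic acid (PivCl, Et3N, LiCl, THF) to give (S)-4-benzyl-3-(but-3-enoyl)oxazolidin-2-one F1. Its sodium enolate (NaN(SiMe3)2, THF, −78 °C) is alkylated at the α-carbon by 14 anti to the benzyl group (Evans alkylation) to give (S)-4-benzyl-3-[(2S,4Z)-2-ethenyl-5-iodohex-4-enoyl]oxazolidin-2-one F2. 9-BBN-H (THF, 0 °C → rt) should hydroborate only the vinyl group to give (S)-4-benzyl-3-[(2R,4Z)-2-[2-(9-borabicyclo[3.3.1]nonan-9-yl)ethyl]-5-iodohex-4-enoyl]oxazolidin-2-one F3. Without isolation, F3 undergoes intramolecular B-alkyl Suzuki–Miyaura coupling (Pd(dppf)Cl2, AsPh3, Cs2CO3, DMF/THF/H2O, rt) to give (S)-4-benzyl-3-[(1R)-4-methylcyclohex-3-ene-1-carbonyl]oxazolidin-2-one F4. MeNHOMe·HCl/AlMe3 (CH2Cl2, 0 °C) gives (1R)-N-methoxy-N,4-dimethylcyclohex-3-ene-1-carboxamide F5, and Grignard reagent 21 (THF, 0 °C) then gives ketone 25.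

Step 4 (methyl delivered to the wrong alkyne carbon, leakage of syn-stereocontrol, or reduction of the alkyne by iron hydride species would erode the Z alkene). The fallback sets out from iodide 3 and comes back at alcohol 9, so it does not depend on the alkynol of step 3 either. 3-[(tert-Butyldimethylsilyl)oxy]propanal and methyl 2-[bis(2,2,2-trifluoroethoxy)phosphoryl]propanoate (KN(SiMe3)2, 18-crown-6, THF, −78 °C; Still–Gennari olefination) give methyl (2Z)-5-[(tert-butyldimethylsilyl)oxy]-2-methylpent-2-enoate F6. iBu2AlH (CH2Cl2, −78 °C) gives (2Z)-5-[(tert-butyldimethylsilyl)oxy]-2-methylpent-2-en-1-ol F7, and CBr4/PPh3 gives tert-butyl{[(3Z)-5-bromo-4-methylpent-3-en-1-yl]oxy}dimethylsilane F8. Iodide 3 is converted (Mg, THF) into [(3S,7S,11S)-3,7,11,15-tetramethylhexadecyl]magnesium iodide F9, which is coupled at the primary allylic carbon of F8 under Li2CuCl4 catalysis (THF, −78 → 0 °C) to give tert-butyldimethyl{[(3Z,8S,12S,16S)-4,8,12,16,20-pentamethylhenicos-3-en-1-yl]oxy}silane F10. Bu4NF (THF) then gives alcohol 9.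

Step 13 (enolisation of the α-branched ketone by the reagent or its aluminium by-product, leading to epimerisation at the ring stereocentre or to stalled conversion). The fallback sets out from ketone 25 and comes back at target 26. Me3SiCH2MgCl premixed with CeCl3 (THF, −78 °C) should add without enolisation to give (5Z,10S,14S,18S)-6,10,14,18,22-pentamethyl-2-[(1R)-4-methylcyclohex-3-en-1-yl]-1-(trimethylsilyl)tricos-5-en-2-ol F11 (mixture at the carbinol carbon, of no consequence). KH (THF, rt) then induces syn-elimination (Peterson olefination) to give 26.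

**Further compounds**

F1 | step 12 | (S)-4-benzyl-3-(but-3-enoyl)oxazolidin-2-one | C=CCC(=O)N1[C@@H](Cc2ccccc2)COC1=O
F2 | step 12 | (S)-4-benzyl-3-[(2S,4Z)-2-ethenyl-5-iodohex-4-enoyl]oxazolidin-2-one | C/C(I)=C/C[C@@H](C=C)C(=O)N1[C@@H](Cc2ccccc2)COC1=O
F3 | step 12 | (S)-4-benzyl-3-[(2R,4Z)-2-[2-(9-borabicyclo[3.3.1]nonan-9-yl)ethyl]-5-iodohex-4-enoyl]oxazolidin-2-one | C/C(I)=C/C[C@@H](CCB1C2CCCC1CCC2)C(=O)N1[C@@H](Cc2ccccc2)COC1=O
F4 | step 12 | (S)-4-benzyl-3-[(1R)-4-methylcyclohex-3-ene-1-carbonyl]oxazolidin-2-one | O=C([C@H]1CC=C(C)CC1)N1[C@@H](Cc2ccccc2)COC1=O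
F5 | step 12 | (1R)-N-methoxy-N,4-dimethylcyclohex-3-ene-1-carboxamide | CON(C)C(=O)[C@H]1CC=C(C)CC1
F6 | step 4 | methyl (2Z)-5-[(tert-butyldimethylsilyl)oxy]-2-methylpent-2-enoate | COC(=O)/C(C)=C\CCO[Si](C)(C)C(C)(C)C
F7 | step 4 | (2Z)-5-[(tert-butyldimethylsilyl)oxy]-2-methylpent-2-en-1-ol | OC/C(C)=C\CCO[Si](C)(C)C(C)(C)C
F8 | step 4 | tert-butyl{[(3Z)-5-bromo-4-methylpent-3-en-1-yl]oxy}dimethylsilane | BrC/C(C)=C\CCO[Si](C)(C)C(C)(C)C
F9 | step 4 | [(3S,7S,11S)-3,7,11,15-tetramethylhexadecyl]magnesium iodide | I[Mg]CC[C@@H](C)CCC[C@@H](C)CCC[C@@H](C)CCCC(C)C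
F10 | step 4 | tert-butyldimethyl{[(3Z,8S,12S,16S)-4,8,12,16,20-pentamethylhenicos-3-en-1-yl]oxy}silane | CC(C)(C)[Si](C)(C)OCC/C=C(/C)CCC[C@@H](C)CCC[C@@H](C)CCC[C@@H](C)CCCC(C)C
F11 | step 13 | (5Z,10S,14S,18S)-6,10,14,18,22-pentamethyl-2-[(1R)-4-methylcyclohex-3-en-1-yl]-1-(trimethylsilyl)tricos-5-en-2-ol | C[Si](C)(C)CC(O)(CC/C=C(/C)CCC[C@@H](C)CCC[C@@H](C)CCC[C@@H](C)CCCC(C)C)[C@H]1CC=C(C)CC1
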